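Slowness comes first: at 3.0 d the east flask is either still crawling or has stopped, and in that flask waiting can gain no more than what is still open.

the same everywhere: starting material 0.050 M

| run | activator | temperature | remark | time |
|---|---|---|---|---|
| east | 1.3 equiv | 60 °C | the very flask that is asked about, followed so far |  |
| north | 1.3 equiv | 45 °C | run made earlier |  |
| flask | 1.30 equiv | 60 °C |  | 3.0 d |

| run | time / h | ring / % |
|---|---|---|
| east | 5.00 | 79.7 |
| east | 8.00 | 82.3 |
| east | 10.0 | 81.3 |
| east | 15.0 | 82.0 |
| east | 25.0 | 82.6 |
| east | 40.0 | 82.2 |
| east | 60.0 | 84.0 |
| north | 10.0 | 49.9 |
| north | 15.0 | 63.2 |
| north | 20.0 | 70.8 |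
| north | 30.0 | 78.8 |
| north | 48.0 | 81.3 |
| north | 96.0 | 79.4 |
| north | 120 | 79.9 |

(readings scatter by 1 percentage point)

- Tuesday's: at 3.0 d take out 90% of the ring then present, then wait 6.0 d
- Friday's: at 3.0 d raise the temperature by 25 K, then wait 6.0 d
- Wednesday's: change nothing and wait 6.0 d more
- Thursday's: at 3.0 d add activator, 100% of the amount charged, then wait 6.0 d

- removed ring is counted in
- additions bring no volume worth counting

- ring, in percent of the starting material first charged, at 3.0 d
- what to do for the largest gain in ring; "none" if nothing gains more than 2 percentage points (Tuesday's / Friday's / Wednesday's / Thursday's / none)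
- ring present, with what was taken out counted in, in percent of the starting material first charged, after Friday's
- ring present, with what was taken out counted in, in percent of the starting material first charged, after Thursday's

1. Bound on the half-life from above. In the north run, the room under the last reading falls from 30 percentage points to 9.1 points between 10.0 h and 20.0 h. That is a half-life of 5.81 h. The east flask is quicker: at 5.00 h it reads 79.7%, more than north's 49.9% at 10.0 h. So at 3.0 d its count is at least 12.4, the count being elapsed time over the half-life of the approach to the level.

2. Tightening. East's readings from 25.0 h on average 82.9%. Its first reading lies 3.2 points below that, which gives a half-life of roughly 1.07 h, rough since each reading scatters by 1 point. Even north's half-life leaves the east flask room of 0.015 points at 3.0 d, less than 2 points.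

3. Bracket on the ring at 3.0 d. The charge allows 100%, but the late readings tighten this to between 82.2% and 84.0%. I commit to 82.9%.

4. The count says the east flask has stopped, not why. A balance answers a removal; a one-way reaction that has stopped does not. The readings do not separate the two, and I take the one-way reaction, so my answer is none.

The forecast puts the ring at 82.5%, inside my bracket, but parts from me with Tuesday's, and gives 84% after Friday's and 82.7% after Thursday's, for “I favour an equilibrium”.

The flask gives 83.1% at 3.0 d, and its best is none, with 83.1% after Friday's and 83.1% after Thursday's.

    starting material + activator → activated form (k = 0.00842 /M/s, Ea = 75.0 kJ/mol)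
    activated form → ring (k = 2.13 × 10⁻⁴ /s, Ea = 103 kJ/mol)
    starting material + activated form → open dimer (k = 5.13 × 10⁻⁴ /M/s, Ea = 64.0 kJ/mol)
    2 starting material → self-condensation product (k = 0.00133 /M/s, Ea = 67.0 kJ/mol)
    (constants at 60 °C)

At 72.0 h starting material, the limiting reagent, stands at 0% of its charge, with activator at 34.7% of its own charge. Half the count, 6.20 at 36.0 h, already leaves room of 1.1 points, less than 2 points, and the flask then holds 83.1%.

Take the neighbour flask with 2.20 equiv of activator, hotter than north and richer in activator. I count at least 12.4 again, so I expect it to have stopped by 3.0 d, though the count gives no level. It ends with starting material at 0% and ring at 90.0%.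

(The data were generated by integration for substances that don't exist; scatter was added.)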